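## Structural features

The target is a daucane ester, a trans-fused bicyclo[5.3.0]decane in which a cyclopentane (C1–C5) and a cycloheptane (C1, C5–C10) share the C1–C5 bond. The numbering used throughout is: C1 angular carbon with CH3, C2 and C3 the five-ring CH2 groups, C4 the carbinol carbon with the isopropyl group, C5 the ring-fusion CH, C6 CH–OAr, C7 C=O, C8 C(OH)CH3, C9 CH–OH, C10 the seven-ring CH2. β is the face of the C1 methyl and α the opposite face. There are six stereocentres: quaternary C1 stands next to the ring-fusion methine C5, C4–C5–C6 are contiguous, and C8–C9 are contiguous. The 4-OH is β, whereas H-5, the 6-aroyloxy group and the hydroxyls at C8 and C9 are all α. The C7 ketone is at once an α-ketol (C8), a β-hydroxy ketone (C9, retro-aldol) and an α-acyloxy ketone (C6, epimerisable, acyl shift); the 4-hydroxybenzoate is base-labile, and the C4 carbinol is ionisable for as long as C5 is sp2. The real difficulty is the quaternary C1 beside a trans 5–7 fusion, combined with four adjacent oxygenated carbons (C6–C9) on a flexible ring. The key step uses C4, taken as a ketone, both as the acceptor of a vinylcarbenoid centred on C5 (vinyl group = C6, C7) and, through C3 and C2, as the tether to a C1=C10–C9=C8 silyloxydiene, so that both rings form in one operation.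

## Logic of the disconnections

26 ⇒ 25 ⇒ 23 + 24. The acyl C–O bond at C6 and the two acid-labile protecting groups are cut first. The aryl ester is the most base-sensitive group and the best candidate for acyl migration, so it should enter last. This removes the arene and leaves one free secondary hydroxyl. The forward step must acylate C6–OH beside the tertiary C4–OH, and the final unmasking must be acidic and mild.

23 ⇒ 22. The C6–O bond is cut. In 22 the ketone can enolise only towards C6, because C8 is fully substituted, so the regiochemistry is automatic. The oxidant must arrive on the α face; this is also the equatorial, more stable position.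

22 ⇒ 21 ⇒ 20. The ketal is removed and the C5–H bond is cut, returning C5=C6 in conjugation with C7=O. The trans ring fusion is thereby left to a late reduction of an enone. The forward reduction must put hydrogen on the α face of C5 and must not expel the oxygens at C4 and C8, which is why they are carried as free hydroxyls (alkoxides under the conditions).

20 ⇒ 19. Both C–O bonds at C8 and C9 are cut together. A syn-dihydroxylation makes the cis relation certain and leaves only the choice of face open. It must select C8=C9 over the hindered C5=C6 and attack anti to the angular methyl.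

19 ⇒ 17 (through 18). The C7=O bond and the C8=C9 double bond are cut. C7 is the only hydrogen-bearing allylic position of C5=C6, and an acyloxy group at C9 is then β to the new ketone and leaves by elimination. The ring oxygen delivered by the key step is thus spent to place the C8=C9 alkene. The C–H oxidation must tolerate a free tertiary allylic alcohol.

17 ⇒ 16 ⇒ 14. The acetyl group and the C9–H bond are removed, returning the C9 silyl enol ether. The enol ether serves as a masked ketone while C4 is elaborated. The C9 configuration is of no consequence.

14 ⇒ 12 + 13. The C4–isopropyl bond is cut. 12 has a single carbonyl group, so no chemoselectivity problem arises. The addition must be 1,2 and anti to the angular methyl so that the hydroxyl ends β.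

12 ⇒ 10 (key step). The C1–C5 and C7–C8 bonds are cut. Both rings open to an acyclic vinyl diazoketone that carries an E trisubstituted alkene and a Z silyl enol ether (chain C3 = C5, C1 = C7, C7 = C1, C10 = C8 of the bicycle). The forward step needs enantioface control at the alkene and a cis-divinylcyclopropane.

10 ⇒ 9 ⇒ 7 + 8. The diazo group and then the C3–C4 bond of the chain are cut. The acidic allyl ketone is made only after the silyloxydiene is in place; a later enolisation would have to choose between two enolisable ketones. The acceptor in 7 must take exactly one equivalent of 8.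

7 ⇒ 6 ⇒ 5 ⇒ 4 ⇒ 1 + 2. The O–Si bond, the amide, the oxidation level, and finally the methyl-bearing alkene are undone. The E geometry comes from a syn-carbometalation of the alkyne 1 and not from a ketone olefination, which would give E/Z mixtures. The alkenyl–metal intermediate must add to 2 with retention.

## Other disconnections considered

Alternative 1: The cut is the C6–C7 bond, reached by inserting a sulfonyl group between the two carbons. In the forward direction the eight-membered sulfone A2, treated with KOH and CCl4 in tert-butanol, is chlorinated next to sulfur and contracts by 1,3-elimination and loss of SO2 to the cycloheptene A1.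
- In its favour: A1 already holds the trans fusion, the C4 carbinol and the cis-8,9-diol; the new alkene sits where the last two oxygens are needed; the reaction is robust and needs no chiral catalyst.
- Against it: the step forms one bond and no stereocentre, so C1, C4, C5, C8 and C9 must all be built and correlated beforehand, probably from two chiral fragments. The C6=C7 alkene must then be oxidised with regiocontrol (ester at C6, ketone at C7). CCl4 is an undesirable reagent.
- Comparison: on structure, A1 is closer to the target than 12, and here Alternative 1 is the better plan. On mechanism it is at least the equal of the carbenoid route in reliability. On step economy it is weaker, since the chosen step makes two bonds, two rings and two stereocentres from an acyclic chain of six steps.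

Alternative 2: The cuts are the C1–C5 and C9–C10 bonds. In the forward direction the silyloxypyranone A4 is heated, the silyl group shifts between the two oxygens, and the resulting five-atom dipole adds across the tethered 1,1-disubstituted alkene ((5+2) cycloaddition) to give the oxygen-bridged adduct A3.
- In its favour: two bonds and two rings form, C1 is set, and A3 carries an oxygen or a reactive site at each of C6–C9. On oxidation-state economy it is better than the chosen plan, in which 12 has oxygen only at C9. No diazo compound is handled, which is also a point in its favour.
- Against it: the bridging oxygen ends on C5, where the target has hydrogen, so a C–O bond at a fully substituted carbon must be cleaved reductively with control of the ring fusion. The tertiary carbinol C4 must be made enantiopure first, and it must relay its configuration to C1 through a flexible tether.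
- Comparison: on structure, A3 is richer in oxygen but has one bond too many. On mechanism, both are pericyclic cascades; the chosen one depends on a chiral catalyst, the alternative on substrate control. On step economy the two should be similar, the bridge cleavage offsetting the saving in oxidations.

Alternative 3: The cut is the C1–C10 bond. In the forward direction the 2-methylenetetrahydrofuran A6, on heating, rearranges ([3,3], Claisen) so that the exocyclic CH2 bonds to the methyl-bearing alkene carbon and the ring C–O bond breaks, giving the cycloheptenone A5.
- In its favour: the quaternary C1 arises by chirality transfer from a C–O stereocentre and needs no chiral catalyst. The C8 oxygen and its methyl are present from the start, which is better than in the chosen plan. The C4 ketone is protected for a late isopropyl addition.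
- Against it: the step forms one C–C bond and one ring. The ring constraint forces a boat transition state at high temperature, and the enol ether substrate is acid-sensitive. In A5 the ketal spans C7/C8 and the ketone is at C9, so the C8/C9 cis-diol would have to come from a ketone reduction whose facial outcome is doubtful, and C6 and C5 still need the same late operations as here.
- Comparison: on structure it is ahead at C8, behind at C9. On mechanism it is the equal of the Cope half of the chosen step. On step economy it is probably longer, since a functionalised cyclopentene and the tetrahydrofuran must be joined before the key step.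

Key step: step 7

Remark: the sense of induction of Rh2(S-PTAD)4 in this intramolecular, ketone-tethered case cannot be predicted with confidence; the S catalyst is written, and Rh2(R-PTAD)4 replaces it if the first run shows that it is the one that leads to 12.

Remark: in 12 the C8 methyl is placed trans to the angular methyl (8α), as the boat transition state demands for a Z enol ether; this centre disappears in step 11.

Remark: 24 is taken as a purchasable acid.

Step 1
Reactants: 1 pent-4-yn-1-ol; 2 propanal
Product: 4 (E)-5-methyloct-4-ene-3,8-diol (racemic at C3), via alkenylalane 3 (not isolated)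
Conditions: Me3Al, Cp2ZrCl2 (25 mol %), CH2Cl2, 0 °C → rt; then MeLi, THF, −78 °C; 2, −78 → 0 °C; aq. potassium sodium tartrate
Reagents that add atoms: trimethylaluminium, C[Al](C)C; propanal (2), CCC=O
Why: Zirconocene-catalysed carboalumination (Negishi) adds CH3 and Al syn across the terminal alkyne with the metal on the terminal carbon, so 3 is the E alkenylalane; its alanate transfers the alkenyl group to 2 with retention of geometry. The new carbinol centre is racemic and is oxidised in step 2.

Step 2
Reactants: 4 (E)-5-methyloct-4-ene-3,8-diol
Product: 5 (E)-4-methyl-6-oxooct-4-enoic acid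
Conditions: TEMPO (20 mol %), PhI(OAc)2, MeCN–H2O, rt
Reagents that add atoms: water, O
Why: Oxoammonium oxidation converts the allylic secondary alcohol into the enone and the primary alcohol, through the aldehyde hydrate, into the acid; the nearly neutral, chromium-free medium should leave the E alkene untouched.

Step 3
Reactants: 5 (E)-4-methyl-6-oxooct-4-enoic acid
Product: 6 (E)-N-methoxy-N,4-dimethyl-6-oxooct-4-enamide
Conditions: CDI, CH2Cl2, rt; then MeNHOMe·HCl, rt
Reagents that add atoms: N,O-dimethylhydroxylamine hydrochloride, CNOC.Cl
Why: Acyl imidazole formation and aminolysis (amide coupling) give the N-methoxy-N-methylamide, which does not enolise in step 4 and accepts exactly one Grignard equivalent in step 5.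

Step 4
Reactants: 6 (E)-N-methoxy-N,4-dimethyl-6-oxooct-4-enamide
Product: 7 (4E,6Z)-6-(tert-butyldimethylsilyloxy)-N-methoxy-N,4-dimethylocta-4,6-dienamide
Conditions: TBSOTf, Et3N, CH2Cl2, −78 → 0 °C
Reagents that add atoms: tert-butyldimethylsilyl trifluoromethanesulfonate, CC(C)(C)[Si](C)(C)OS(=O)(=O)C(F)(F)F
Why: Soft enolisation: O-silylation of the enone carbonyl and amine deprotonation at the α′ CH2 of the ethyl group give the cross-conjugated 2-silyloxydiene, and ethyl ketones should give the Z enol ether (CH3 cis to OSi) that the Cope step needs. The amide is not enolised, which is the reason for installing the diene before the acidic allyl ketone exists.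

Step 5
Reactants: 7 (4E,6Z)-6-(tert-butyldimethylsilyloxy)-N-methoxy-N,4-dimethylocta-4,6-dienamide; 8 allylmagnesium bromide
Product: 9 (7E,9Z)-9-(tert-butyldimethylsilyloxy)-7-methylundeca-1,7,9-trien-4-one
Conditions: 8, THF, −78 °C; cold aq. NH4Cl
Reagents that add atoms: allylmagnesium bromide (8), C=CC[Mg]Br
Why: The chelated tetrahedral intermediate of the N-methoxy-N-methylamide stops at mono-addition and gives the β,γ-unsaturated ketone on quench; silyl enol ethers are inert to Grignard reagents at low temperature. Partial migration of the double bond into conjugation would not matter, since both isomers give the same dienolate in step 6.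

Step 6
Reactants: 9 (7E,9Z)-9-(tert-butyldimethylsilyloxy)-7-methylundeca-1,7,9-trien-4-one
Product: 10 (7E,9Z)-9-(tert-butyldimethylsilyloxy)-3-diazo-7-methylundeca-1,7,9-trien-4-one
Conditions: p-ABSA, DBU, MeCN, 0 °C; used at once
Reagents that add atoms: 4-acetamidobenzenesulfonyl azide, CC(=O)Nc1ccc(cc1)S(=O)(=O)N=[N+]=[N-]
Why: Regitz diazo transfer: DBU deprotonates the doubly activated C3 methylene (allylic and α to the ketone) and the dienolate takes the diazo group at C3, giving the vinyl diazoketone. p-ABSA is the safer sulfonyl azide; 10 can close to a pyrazole on standing, so it is kept cold and carried straight into step 7.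

Step 7
Reactants: 10 (7E,9Z)-9-(tert-butyldimethylsilyloxy)-3-diazo-7-methylundeca-1,7,9-trien-4-one
Product: 12 9-(tert-butyldimethylsilyloxy)-1β,8α-dimethylbicyclo[5.3.0]deca-5,9-dien-4-one, via divinylcyclopropane 11 (not isolated)
Conditions: Rh2(S-PTAD)4 (1 mol %), hexanes, slow addition of 10, −40 °C → rt; then toluene, 80–110 °C
Reagents that add atoms: none
Why: Loss of N2 at the dirhodium centre gives a donor/acceptor vinylcarbenoid, which cyclopropanates the tethered C7=C8 alkene of the chain in a concerted, asynchronous [2+1] addition and thereby closes the five-membered ring as the bicyclo[3.1.0]hexan-2-one 11. Because the alkene is E and the three-atom tether enforces a cis ring fusion, the carbenoid vinyl group, the bridgehead methyl and the silyloxypropenyl group lie on one face of the cyclopropane, so the two vinyl groups are cis. On warming, 11 undergoes a [3,3] shift through the boat transition state that cis-divinylcyclopropanes must adopt: the cyclopropane bond between the two vinyl-bearing carbons breaks, the terminal CH2 of the vinyl group bonds to the CH(CH3) terminus of the enol ether, and the seven-membered ring closes by strain-driven ring expansion. C1 is set in the cyclopropanation by the enantioface selection of the chiral carboxylate catalyst and is not touched afterwards; C8 is set by the Z enol ether geometry, which keeps its methyl on the outside of the boat and hence trans to the angular methyl. The closest known reaction type is the dirhodium-catalysed tandem cyclopropanation–Cope rearrangement of vinyldiazo compounds with dienes (formal (4+3) cycloaddition), run here intramolecularly with a ketone as acceptor; the phthalimido-adamantylglycinate catalyst is chosen because it copes better with ketone acceptors than the prolinate catalysts do. The step needs site selectivity for the proximal alkene over the more electron-rich enol ether, which the tether length secures (five-ring against seven-ring closure), and a cis-divinyl arrangement, which the E alkene secures. The bridgehead methyl is syn to both vinyl groups and crowds the boat, so the rearrangement is expected to need the heating period in toluene.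

Step 8
Reactants: 12 9-(tert-butyldimethylsilyloxy)-1β,8α-dimethylbicyclo[5.3.0]deca-5,9-dien-4-one; 13 isopropylmagnesium chloride
Product: 14 (8βH)-9-(tert-butyldimethylsilyloxy)dauca-5,9-dien-4β-ol
Conditions: 13, CeCl3, THF, −78 °C; aq. NH4Cl
Reagents that add atoms: isopropylmagnesium chloride (13), CC(C)[Mg]Cl
Why: 1,2-Addition of the organocerium reagent (which suppresses enolisation, β-hydride reduction and conjugate addition) to the only carbonyl of 12, the C9 ketone being masked as its silyl enol ether. The angular methyl is pseudo-axial over the β face of the five-membered ring, so the isopropyl group should enter from the α face and leave the hydroxyl β.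

Step 9
Reactants: 14 (8βH)-9-(tert-butyldimethylsilyloxy)dauca-5,9-dien-4β-ol
Product: 16 (8βH)-dauc-5-ene-4β,9-diol (both C9 epimers), via hydroxy ketone 15 (not isolated)
Conditions: Bu4NF, AcOH, THF, 0 °C; then MeOH, NaBH4, 0 °C
Reagents that add atoms: none
Why: Fluoride cleaves the silyl enol ether (the buffer protonates the enolate at C10 and leaves C8 alone) and borohydride reduces the liberated ketone in the same flask. The C9 carbinol is only a leaving-group precursor, so both epimers are carried on; the acid-sensitive tertiary allylic alcohol sees no strong acid.

Step 10
Reactants: 16 (8βH)-dauc-5-ene-4β,9-diol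
Product: 17 (8βH)-4β-hydroxydauc-5-en-9-yl acetate (both C9 epimers)
Conditions: Ac2O, pyridine, DMAP (cat.), CH2Cl2, rt
Reagents that add atoms: acetic anhydride, CC(=O)OC(C)=O
Why: Acylation of the secondary alcohol (the hindered tertiary C4 hydroxyl should not react) protects C9 against oxidation in step 11 and turns it into a leaving group β to the future ketone.

Step 11
Reactants: 17 (8βH)-4β-hydroxydauc-5-en-9-yl acetate
Product: 19 4β-hydroxydauca-5,8-dien-7-one, via acetoxy enone 18 (not isolated)
Conditions: Rh2(cap)4 (dirhodium tetrakis(caprolactamate), 1 mol %), t-BuOOH (aq.), ClCH2CH2Cl, 40 °C; then DBU, CH2Cl2, rt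
Reagents that add atoms: tert-butyl hydroperoxide, CC(C)(C)OO
Why: Allylic oxidation by tert-butylperoxyl radicals: C7 is the only allylic position of the C5=C6 alkene that carries hydrogen (C1 and C4 are quaternary), as in the oxidation of Δ5 steroids to 7-ketones. The β-acetoxy ketone 18 then loses acetic acid by E1cB with DBU from either C9 epimer, which erases C8 and C9 and gives the cross-conjugated dienone.

Step 12
Reactants: 19 4β-hydroxydauca-5,8-dien-7-one
Product: 20 4β,8α,9α-trihydroxydauc-5-en-7-one
Conditions: K2OsO4·2H2O (2 mol %), NMO, citric acid, t-BuOH–H2O, rt
Reagents that add atoms: N-methylmorpholine N-oxide, C[N+]1([O-])CCOCC1; water, O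
Why: Catalytic syn-dihydroxylation should take the C8=C9 bond, because C5=C6 is flanked by two quaternary carbons; both C–O bonds form on one face, which fixes the cis relation of the two hydroxyls. Attack anti to the pseudo-axial angular methyl, which is homoallylic to C9 as in steroid 2-enes, should place both hydroxyls α.

Step 13
Reactants: 20 4β,8α,9α-trihydroxydauc-5-en-7-one
Product: 21 4β,8α,9α-trihydroxy-5αH-daucan-7-one
Conditions: Li, NH3 (l), THF, −78 °C; then NH4Cl
Reagents that add atoms: none
Why: Dissolving-metal reduction of the enone: two electrons and protonation at the β carbon C5 give the lithium enolate, and axial protonation of the pyramidal C5 carbanion should give the more stable trans fusion (H-5 α), as with Δ5-7-keto steroids. The three hydroxyls are present as alkoxides, which are not leaving groups, so neither the γ oxygen at C4 nor the α′ oxygen at C8 should be expelled.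

Step 14
Reactants: 21 4β,8α,9α-trihydroxy-5αH-daucan-7-one
Product: 22 4β-hydroxy-8α,9α-(isopropylidenedioxy)-5αH-daucan-7-one
Conditions: Me2C(OMe)2, PPTS (cat.), acetone, rt
Reagents that add atoms: 2,2-dimethoxypropane, COC(C)(C)OC
Why: Acid-catalysed transketalisation closes the dioxolane on the cis-8,9-diol, while the tertiary C4 hydroxyl cannot form a cyclic ketal and stays free. The ketal blocks retro-aldol cleavage and α-ketol rearrangement in step 15 and leaves a single acylable hydroxyl for step 16.

Step 15
Reactants: 22 4β-hydroxy-8α,9α-(isopropylidenedioxy)-5αH-daucan-7-one
Product: 23 4β,6α-dihydroxy-8α,9α-(isopropylidenedioxy)-5αH-daucan-7-one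
Conditions: KN(SiMe3)2 (excess), THF, −78 °C; 2-(phenylsulfonyl)-3-phenyloxaziridine; aq. NH4Cl
Reagents that add atoms: 2-(phenylsulfonyl)-3-phenyloxaziridine, O=S(=O)(c1ccccc1)N1OC1c1ccccc1
Why: The ketone can enolise only towards C6 because C8 is fully substituted; the potassium enolate is hydroxylated by the N-sulfonyloxaziridine (enolate oxidation), which should approach C6 from the α face, away from the angular methyl and the C8 methyl. The α (equatorial) hydroxyl is also the more stable epimer.

Step 16
Reactants: 23 4β,6α-dihydroxy-8α,9α-(isopropylidenedioxy)-5αH-daucan-7-one; 24 4-(methoxymethoxy)benzoic acid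
Product: 25 4β-hydroxy-8α,9α-(isopropylidenedioxy)-7-oxo-5αH-daucan-6α-yl 4-(methoxymethoxy)benzoate
Conditions: 24, EDC·HCl, DMAP, CH2Cl2, rt
Reagents that add atoms: 4-(methoxymethoxy)benzoic acid (24), COCOc1ccc(cc1)C(=O)O
Why: Steglich esterification acylates the secondary C6 hydroxyl, the tertiary C4 hydroxyl being too hindered to react. The phenol is masked as its methoxymethyl ether so that it cannot compete.

Step 17
Reactants: 25 4β-hydroxy-8α,9α-(isopropylidenedioxy)-7-oxo-5αH-daucan-6α-yl 4-(methoxymethoxy)benzoate
Product: 26 4β,8α,9α-trihydroxy-7-oxo-5αH-daucan-6α-yl 4-hydroxybenzoate (CNP0241001.1)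
Conditions: HCl (2 M aq.), THF–MeOH, rt
Reagents that add atoms: none
Why: Dilute acid hydrolyses the isopropylidene ketal and the aryl methoxymethyl ether in one operation; the ester, the α-ketol and the now non-allylic tertiary carbinol should tolerate these conditions. No base is used that could trigger acyl migration or retro-aldol cleavage.

## Compound list

1 | pent-4-yn-1-ol | C#CCCCO | starting material
2 | propanal | CCC=O | starting material
3 | alkenylalane: dimethyl[(E)-5-(dimethylalumanyloxy)-2-methylpent-1-enyl]alane | C[Al](C)/C=C(\C)CCCO[Al](C)C | intermediate (not isolated)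
4 | (E)-5-methyloct-4-ene-3,8-diol, racemic at C3 | CCC(O)/C=C(\C)CCCO | intermediate
5 | (E)-4-methyl-6-oxooct-4-enoic acid | CCC(=O)/C=C(\C)CCC(=O)O | intermediate
6 | (E)-N-methoxy-N,4-dimethyl-6-oxooct-4-enamide | CCC(=O)/C=C(\C)CCC(=O)N(C)OC | intermediate
7 | (4E,6Z)-6-(tert-butyldimethylsilyloxy)-N-methoxy-N,4-dimethylocta-4,6-dienamide | CON(C)C(=O)CC/C(C)=C/C(O[Si](C)(C)C(C)(C)C)=C/C | intermediate
8 | allylmagnesium bromide | C=CC[Mg]Br | starting material
9 | (7E,9Z)-9-(tert-butyldimethylsilyloxy)-7-methylundeca-1,7,9-trien-4-one | C=CCC(=O)CC/C(C)=C/C(O[Si](C)(C)C(C)(C)C)=C/C | intermediate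
10 | (7E,9Z)-9-(tert-butyldimethylsilyloxy)-3-diazo-7-methylundeca-1,7,9-trien-4-one | C=CC(=[N+]=[N-])C(=O)CC/C(C)=C/C(O[Si](C)(C)C(C)(C)C)=C/C | intermediate
11 | divinylcyclopropane: 5-methyl-6-[(Z)-1-(tert-butyldimethylsilyloxy)prop-1-enyl]-1-vinylbicyclo[3.1.0]hexan-2-one, vinyl, methyl and silyloxypropenyl groups all cis on the three-membered ring | C=C[C@@]12C(=O)CC[C@]1(C)[C@H]2/C(O[Si](C)(C)C(C)(C)C)=C/C | intermediate (not isolated)
12 | 9-(tert-butyldimethylsilyloxy)-1β,8α-dimethylbicyclo[5.3.0]deca-5,9-dien-4-one | O=C1CC[C@]2(C)C=C(O[Si](C)(C)C(C)(C)C)[C@H](C)CC=C12 | intermediate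
13 | isopropylmagnesium chloride | CC(C)[Mg]Cl | starting material
14 | (8βH)-9-(tert-butyldimethylsilyloxy)dauca-5,9-dien-4β-ol (4α-isopropyl) | CC(C)[C@]1(O)CC[C@]2(C)C=C(O[Si](C)(C)C(C)(C)C)[C@H](C)CC=C21 | intermediate
15 | hydroxy ketone: (8βH)-4β-hydroxydauc-5-en-9-one | CC(C)[C@]1(O)CC[C@]2(C)CC(=O)[C@H](C)CC=C21 | intermediate (not isolated)
16 | (8βH)-dauc-5-ene-4β,9-diol, both C9 epimers | CC(C)[C@]1(O)CC[C@]2(C)CC(O)[C@H](C)CC=C21 | intermediate
17 | (8βH)-4β-hydroxydauc-5-en-9-yl acetate, both C9 epimers | CC(C)[C@]1(O)CC[C@]2(C)CC(OC(C)=O)[C@H](C)CC=C21 | intermediate
18 | acetoxy enone: (8βH)-4β-hydroxy-7-oxodauc-5-en-9-yl acetate, both C9 epimers | CC(C)[C@]1(O)CC[C@]2(C)CC(OC(C)=O)[C@H](C)C(=O)C=C21 | intermediate (not isolated)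
19 | 4β-hydroxydauca-5,8-dien-7-one | CC(C)[C@]1(O)CC[C@]2(C)CC=C(C)C(=O)C=C21 | intermediate
20 | 4β,8α,9α-trihydroxydauc-5-en-7-one | CC(C)[C@]1(O)CC[C@]2(C)C[C@H](O)[C@](C)(O)C(=O)C=C21 | intermediate
21 | 4β,8α,9α-trihydroxy-5αH-daucan-7-one (trans-fused) | CC(C)[C@]1(O)CC[C@]2(C)C[C@H](O)[C@](C)(O)C(=O)C[C@H]21 | intermediate
22 | 4β-hydroxy-8α,9α-(isopropylidenedioxy)-5αH-daucan-7-one | CC(C)[C@]1(O)CC[C@]2(C)C[C@@H]3OC(C)(C)O[C@]3(C)C(=O)C[C@H]21 | intermediate
23 | 4β,6α-dihydroxy-8α,9α-(isopropylidenedioxy)-5αH-daucan-7-one | CC(C)[C@]1(O)CC[C@]2(C)C[C@@H]3OC(C)(C)O[C@]3(C)C(=O)[C@H](O)[C@H]21 | intermediate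
24 | 4-(methoxymethoxy)benzoic acid | COCOc1ccc(cc1)C(=O)O | starting material
25 | 4β-hydroxy-8α,9α-(isopropylidenedioxy)-7-oxo-5αH-daucan-6α-yl 4-(methoxymethoxy)benzoate | CC(C)[C@]1(O)CC[C@]2(C)C[C@@H]3OC(C)(C)O[C@]3(C)C(=O)[C@H](OC(=O)c4ccc(OCOC)cc4)[C@H]21 | intermediate
26 | 4β,8α,9α-trihydroxy-7-oxo-5αH-daucan-6α-yl 4-hydroxybenzoate (CNP0241001.1) | CC(C)[C@]1(O)CC[C@]2(C)C[C@H](O)[C@](C)(O)C(=O)[C@H](OC(=O)c3ccc(O)cc3)[C@H]21 | target

## Step count and least certain steps

Total: 17 steps. Longest linear sequence: 17 steps (1 → 26); 2, 8, 13 and 24 are bought.

Step 7 (key step). The most likely failure is insufficient enantioface selection, because the acceptor is a ketone held inside the forming ring, a situation less well matched to chiral dirhodium carboxylates than ester-substituted vinylcarbenoids; loss of 10 to a pyrazole before it meets the catalyst would add to this. The fallback gives up asymmetric catalysis: 10 is cyclised with achiral Rh2(esp)2 (dirhodium bis(α,α,α′,α′-tetramethyl-1,3-benzenedipropanoate)) and heated as before, which should give 12 together with the enantiomer of 12 F1. The two are separated by preparative chromatography on a chiral stationary phase, and the route continues from 12.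

Step 13. The most likely failure is protonation of C5 from the β face (cis fusion), because the energetic preference for a trans junction is smaller in a 5–7 system than in decalins. The fallback replaces thermodynamic protonation by kinetic syn-delivery of hydrogen: 20 is hydrogenated over palladium on carbon (H2, EtOAc), where adsorption on the α face, away from the angular methyl, should give 21 directly (no new compound, F0).

Step 12. The most likely failure is poor facial selectivity, because the cross-conjugated dienone is nearly flat and only the remote angular methyl differentiates its faces. The fallback uses a temporary stereocentre next to the alkene: 19 is reduced at C7 (Luche reduction, NaBH4, CeCl3·7H2O) to the bis-allylic alcohol F2. F2 is osmylated under control of the C7 hydroxyl (anti with OsO4/NMO, syn with OsO4·TMEDA; the C7 epimer is chosen accordingly) to the tetraol F3. The allylic C7 hydroxyl of F3 is re-oxidised with MnO2, returning to the route at 20.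

Step 11. The most likely failure is slow or unselective radical C–H oxidation, because C7 is flanked by a hindered alkene and a branched carbon, and the allylic radical can also be trapped at the C5 terminus. The fallback replaces C–H abstraction by an ene reaction with allylic transposition, as known for Δ5 steroids. Photooxygenation of 17 (O2, light, sensitiser) should give the 5α-hydroperoxide F4, which rearranges on standing to the 7-hydroperoxide F5. Dehydration of F5 with Ac2O/pyridine (Kornblum–DeLaMare) gives 18, which is treated with DBU as in step 11 to reach 19.

Step 8. The most likely failure is β-hydride reduction or enolisation by the branched reagent competing with addition, because the carbonyl is conjugated and flanked by a fully substituted carbon; incomplete facial selectivity is the second concern. The fallback brings in the three carbons as an sp2 nucleophile: 12 is treated with isopropenylmagnesium bromide/CeCl3 to give the isopropenyl carbinol F6. The 1,1-disubstituted alkene of F6 is hydrogenated selectively with RhCl(PPh3)3/H2, which should leave the trisubstituted alkene and the enol ether untouched, returning to the route at 14.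

## Further compounds

F1 | step 7 | enantiomer of 12 | O=C1CC[C@@]2(C)C=C(O[Si](C)(C)C(C)(C)C)[C@@H](C)CC=C12
F0 | step 13 | none | none
F2 | step 12 | dauca-5,8-diene-4β,7-diol (C7 epimers) | CC(C)[C@]1(O)CC[C@]2(C)CC=C(C)C(O)C=C21
F3 | step 12 | dauc-5-ene-4β,7,8α,9α-tetraol (C7 epimers) | CC(C)[C@]1(O)CC[C@]2(C)C[C@H](O)[C@](C)(O)C(O)C=C21
F4 | step 11 | (8βH)-5α-hydroperoxy-4β-hydroxydauc-6-en-9-yl acetate | CC(C)[C@]1(O)CC[C@]2(C)CC(OC(C)=O)[C@H](C)C=C[C@]21OO
F5 | step 11 | (8βH)-7-hydroperoxy-4β-hydroxydauc-5-en-9-yl acetate | CC(C)[C@]1(O)CC[C@]2(C)CC(OC(C)=O)[C@H](C)C(OO)C=C21
F6 | step 8 | 4α-isopropenyl analogue of 14 | CC(=C)[C@]1(O)CC[C@]2(C)C=C(O[Si](C)(C)C(C)(C)C)[C@H](C)CC=C21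
A1 | alternative 1 | trans-fused cycloheptene: 4β-(triethylsilyloxy)-8α,9α-(isopropylidenedioxy)-5αH-dauc-6-ene | CC(C)[C@]1(O[Si](CC)(CC)CC)CC[C@]2(C)C[C@@H]3OC(C)(C)O[C@]3(C)C=C[C@H]21
A2 | alternative 1 | eight-membered cyclic sulfone, SO2 between C6 and C7 | CC(C)[C@]1(O[Si](CC)(CC)CC)CC[C@]2(C)C[C@@H]3OC(C)(C)O[C@]3(C)CS(=O)(=O)C[C@H]21
A3 | alternative 2 | oxygen-bridged (5+2) cycloadduct | CC(C)[C@]1(O[Si](C)(C)C)CC[C@]2(C)C[C@H]3C(=O)C(O[Si](C)(C)C(C)(C)C)=C[C@]21O3
A4 | alternative 2 | 5-(tert-butyldimethylsilyloxy)-4-pyranone with the alkenyl carbinol side chain at C2 | CC(C)[C@](O[Si](C)(C)C)(CCC(C)=C)C1=CC(=O)C(O[Si](C)(C)C(C)(C)C)=CO1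
A5 | alternative 3 | ketal-protected cyclohept-4-enone fused to the cyclopentane | C12(OCCO1)CC[C@]3(C)CC(=O)[C@]4(C)OC(C)(C)O[C@@H]4C=C23
A6 | alternative 3 | 2-methylene-5-(cyclopentenyl)tetrahydrofuran with the 3,4-isopropylidenedioxy group | C=C1O[C@H](C2=C(C)CCC23OCCO3)[C@H]4OC(C)(C)O[C@@]14C
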